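**Strategy**

1. Numbering (daucane) for the bicycle: C1 quaternary fusion carbon (CH3 = C15), C2 CH–O, C3 CH2, C4 C(OH)(i-Pr), C5 fusion CH, C6 CH–O, C7 CH2, C8 C(CH3)= (CH3 = C14), C9 =CH, C10 CH2; β is the face of the C1 methyl group, α the other face.
2. Cuts, in order: the two angelate C–O bonds; the C2–H and C6–H bonds (back to a 2,6-diketone); then C7–C8 and C10–C1 of the seven-membered ring, leaving a cyclopentenyl 2-silyloxydiene C7=C6(OSi)–C5=C1 and a vinylcarbene C8–C9=C10.
3. Enabling feature: the C8=C9 alkene lies 1,4 to the oxygen-bearing C6, so with C6 read as a C5=C6 enol ether the seven-membered ring is a cyclohepta-1,4-diene, the ring a cis-divinylcyclopropane gives on Cope rearrangement.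
4. Ring order forward: the five-membered ring is bought; a cyclopropane (C6, C7, C8) forms and opens in the same flask as the seven-membered ring closes onto the cyclopentene; the two esters go on last.
5. Stereochemistry: the silyloxy carbon of the bought (R)-enone (C2) directs the isopropyl addition (C4) and, with a chiral dirhodium catalyst, the C10–C1 bond (C1); C5 comes from face-selective protonation; C2 (after oxidation) and C6 come from hydride delivered by the C4 hydroxyl; the Z alkenes come from angelic acid.

Key step: step 10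

Assumption: which enantiomer of the dirhodium prolinate catalyst is matched to diene 10 cannot be read from the structure; the route is written with Rh2(S-DOSP)4, and Rh2(R-DOSP)4 takes its place, nothing else changing, if a small trial shows it to be the matched one.

**Route**

Step 1
Reactants: 1 (R)-4-(tert-butyldimethylsilyloxy)cyclopent-2-en-1-one
Product: 2 [(3R,4R)-4-(tert-butyldimethylsilyloxy)-3-methylcyclopent-1-en-1-yl]oxy(trimethyl)silane (methyl trans to the silyloxy group)
Conditions: MeMgBr, CuBr·SMe2 (10 mol%), Me3SiCl, THF, −78 °C; Et3N, then cold aqueous NaHCO3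
Reagents that add atoms: methylmagnesium bromide, C[Mg]Br; chlorotrimethylsilane, C[Si](C)(C)Cl
Why: Copper-catalysed conjugate addition of the Grignard reagent places the methyl group on C3 anti to the C4 silyloxy group, and the chlorosilane present from the start traps the enolate on oxygen before proton transfer could lead to loss of the silyloxy group.

Step 2
Reactants: 2 [(3R,4R)-4-(tert-butyldimethylsilyloxy)-3-methylcyclopent-1-en-1-yl]oxy(trimethyl)silane
Product: 3 (R)-4-(tert-butyldimethylsilyloxy)-3-methylcyclopent-2-en-1-one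
Conditions: Pd(OAc)2 (1.05 equiv), MeCN, 23 °C
Reagents that add atoms: none
Why: Saegusa–Ito oxidation, in which the palladium enolate at C2 loses the C3 hydrogen by β-hydride elimination, returns the enone with the methyl group on its β-carbon and leaves the silyloxy stereocentre untouched.

Step 3
Reactants: 3 (R)-4-(tert-butyldimethylsilyloxy)-3-methylcyclopent-2-en-1-one
Product: 5 (R)-2-bromo-4-(tert-butyldimethylsilyloxy)-3-methylcyclopent-2-en-1-one, via dibromo ketone 4 (not isolated)
Conditions: Br2, CH2Cl2, 0 °C; then Et3N, 0 → 23 °C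
Reagents that add atoms: bromine, BrBr
Why: α-Bromination of an enone by bromine addition and amine-induced E1cB loss of HBr (α-hydrogen removed, β-bromide expelled) leaves bromine on C2, and the amine keeps the silyl ether away from acid.

Step 4
Reactants: 5 (R)-2-bromo-4-(tert-butyldimethylsilyloxy)-3-methylcyclopent-2-en-1-one
Product: 6 (1R,4R)-2-bromo-4-(tert-butyldimethylsilyloxy)-3-methyl-1-(propan-2-yl)cyclopent-2-en-1-ol (hydroxyl cis, isopropyl trans to the silyloxy group)
Conditions: i-PrMgCl, anhydrous CeCl3, THF, −78 °C; aqueous NH4Cl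
Reagents that add atoms: isopropylmagnesium chloride, CC(C)[Mg]Cl
Why: Organocerium 1,2-addition (Imamoto conditions) suppresses enolisation, reduction and halogen–metal exchange, and the reagent approaches the carbonyl group on the face opposite the C4 silyloxy group, which sets the tertiary carbinol.

Step 5
Reactants: 6 (1R,4R)-2-bromo-4-(tert-butyldimethylsilyloxy)-3-methyl-1-(propan-2-yl)cyclopent-2-en-1-ol; 7 N-methoxy-N-methylacetamide
Product: 9 1-[(3R,5R)-3-(tert-butyldimethylsilyloxy)-5-hydroxy-2-methyl-5-(propan-2-yl)cyclopent-1-en-1-yl]ethan-1-one, via dilithio alkoxide 8 (not isolated)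
Conditions: t-BuLi (3.1 equiv), Et2O, −78 °C; then 7, −78 → 0 °C; aqueous NH4Cl
Reagents that add atoms: none
Why: After deprotonation of the hydroxyl group, bromine–lithium exchange gives a vinyllithium that is acylated once only in a Weinreb ketone synthesis, because the chelated tetrahedral adduct survives until the quench.

Step 6
Reactants: 9 1-[(3R,5R)-3-(tert-butyldimethylsilyloxy)-5-hydroxy-2-methyl-5-(propan-2-yl)cyclopent-1-en-1-yl]ethan-1-one
Product: 10 (3R,5R)-3-(tert-butyldimethylsilyloxy)-2-methyl-5-(propan-2-yl)-5-(triethylsilyloxy)-1-[1-(triethylsilyloxy)ethenyl]cyclopent-1-ene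
Conditions: Et3SiOTf (3 equiv), Et3N (5 equiv), CH2Cl2, −78 → 0 °C
Reagents that add atoms: triethylsilyl trifluoromethanesulfonate, CC[Si](CC)(CC)OS(=O)(=O)C(F)(F)F
Why: Silyl triflate and amine silylate the tertiary alcohol and convert the methyl ketone, by soft enolisation at the acetyl methyl group, into the cross-conjugated 2-silyloxydiene (kinetic enol silyl ether formation) without touching a stereocentre.

Step 7
Reactants: 11 methyl acetoacetate
Product: 12 methyl 2-diazo-3-oxobutanoate
Conditions: 4-acetamidobenzenesulfonyl azide, Et3N, MeCN, 0 → 23 °C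
Reagents that add atoms: 4-acetamidobenzenesulfonyl azide, CC(=O)Nc1ccc(cc1)S(=O)(=O)N=[N+]=[N-]
Why: Regitz diazo transfer to the doubly activated methylene group of a β-keto ester is a standard, reliable reaction.

Step 8
Reactants: 12 methyl 2-diazo-3-oxobutanoate
Product: 13 methyl 2-diazo-3-hydroxybutanoate (racemic)
Conditions: NaBH4, MeOH, 0 °C
Reagents that add atoms: none
Why: Borohydride reduction is chemoselective for the ketone, the ester and the diazo group being inert at this temperature.

Step 9
Reactants: 13 methyl 2-diazo-3-hydroxybutanoate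
Product: 15 methyl 2-diazobut-3-enoate, via dichlorophosphate ester 14 (not isolated)
Conditions: POCl3, Et3N, CH2Cl2, 0 °C; cold work-up, used at once as a pentane solution
Reagents that add atoms: none
Why: Dehydration by phosphorylation of the alcohol and amine-induced elimination gives the conjugated vinyl diazo ester, which is kept cold and used immediately because it cyclises to a pyrazole on standing.

Step 10
Reactants: 10 (3R,5R)-3-(tert-butyldimethylsilyloxy)-2-methyl-5-(propan-2-yl)-5-(triethylsilyloxy)-1-[1-(triethylsilyloxy)ethenyl]cyclopent-1-ene; 15 methyl 2-diazobut-3-enoate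
Product: 17 methyl (1R,2R,4R)-2β-(tert-butyldimethylsilyloxy)-4β,6-bis(triethylsilyloxy)dauca-5,8-dien-14-oate (ester on C8; C8=C9 and C5=C6 alkenes), via cis-divinylcyclopropane 16 (not isolated)
Conditions: Rh2(S-DOSP)4 (dirhodium tetrakis[(S)-N-(4-dodecylbenzenesulfonyl)prolinate], 2 mol%), hexanes, 15 (3 equiv) added slowly at −40 °C, then 23 °C; then 60 °C
Reagents that add atoms: none
Why: The dirhodium carboxylate turns 15 into a donor/acceptor vinylcarbenoid whose carbene carbon (future C8) cyclopropanates only the electron-rich, unhindered terminal C6=C7 enol ether alkene of 10, the vinyl group ending cis to the cyclopentenyl group, and cyclopropane 16 then rearranges through a boat transition state, breaking C6–C8 and forming C10–C1; this tandem cyclopropanation/Cope rearrangement is the known formal (4+3) cycloaddition of vinyldiazoacetates with silyloxydienes. The seven-membered ring is closed onto the bought cyclopentene by a concerted six-electron [3,3]-sigmatropic shift (net new bonds C7–C8 and C10–C1), the three-membered ring opening in the same event and its strain driving the reaction. The one new stereocentre that remains, quaternary C1, is set because the Cope step is stereospecific: the catalyst fixes the configuration of the cyclopropane carbon C6, and that configuration decides which face of the C5=C1 alkene meets C10, here the α face, anti to the neighbouring C2 silyloxy group, so that catalyst and substrate reinforce each other. The step needs site selectivity, secured because the crowded tetrasubstituted ring alkene is inert to the bulky carbenoid yet still serves as a Cope terminus, and facial selectivity at C1, secured by the C2 silyl ether together with the matched catalyst. The tertiary alcohol is carried as its silyl ether so that O–H insertion cannot compete.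

Step 11
Reactants: 17 methyl (1R,2R,4R)-2β-(tert-butyldimethylsilyloxy)-4β,6-bis(triethylsilyloxy)dauca-5,8-dien-14-oate
Product: 18 (1R,2R,4R)-2β-(tert-butyldimethylsilyloxy)-4β,6-bis(triethylsilyloxy)dauca-5,8-dien-14-ol
Conditions: i-Bu2AlH (2.5 equiv), CH2Cl2, −78 °C; aqueous potassium sodium tartrate
Reagents that add atoms: none
Why: 1,2-Reduction of the α,β-unsaturated ester by the aluminium hydride at low temperature gives the primary allylic alcohol, and neither the hydride nor the neutral work-up touches the enol and alkyl silyl ethers.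

Step 12
Reactants: 18 (1R,2R,4R)-2β-(tert-butyldimethylsilyloxy)-4β,6-bis(triethylsilyloxy)dauca-5,8-dien-14-ol
Product: 20 (1R,2R,4R)-2β-(tert-butyldimethylsilyloxy)-4β,6-bis(triethylsilyloxy)dauca-5,8-diene, via allylic mesylate 19 (not isolated)
Conditions: MsCl, Et3N, THF, −20 °C; then LiEt3BH, −20 → 0 °C
Reagents that add atoms: none
Why: Deoxygenation of a primary allylic alcohol by mesylation and SN2 displacement with the trialkylborohydride (Super-Hydride reduction) attacks the unhindered primary carbon, so the C8=C9 alkene stays in place, and the basic, water-free medium spares the enol silyl ether.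

Step 13
Reactants: 20 (1R,2R,4R)-2β-(tert-butyldimethylsilyloxy)-4β,6-bis(triethylsilyloxy)dauca-5,8-diene
Product: 21 (1R,2R,4R,5R)-2β,4β-dihydroxydauc-8-en-6-one (trans-fused, 5α-H)
Conditions: Bu4NF (6 equiv), AcOH (6 equiv), THF, 0 → 40 °C
Reagents that add atoms: none
Why: Fluoride desilylation cleaves the enol silyl ether first and acetic acid protonates the freed enolate at C5 on the α face, the β face being screened by the C1 methyl group and the still silylated C2 and C4 oxygens, which gives the trans ring fusion (also expected to be the more stable one, with C6 beside the C4 oxygen and away from the isopropyl group); the buffer then lets the two remaining silyl ethers come off without retro-aldol cleavage, dehydration or migration of the C8=C9 alkene into conjugation.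

Step 14
Reactants: 21 (1R,2R,4R,5R)-2β,4β-dihydroxydauc-8-en-6-one
Product: 22 (1R,4R,5R)-4β-hydroxydauc-8-ene-2,6-dione
Conditions: Dess–Martin periodinane, NaHCO3, CH2Cl2, 0 → 23 °C
Reagents that add atoms: none
Why: Dess–Martin oxidation converts the only secondary alcohol into the ketone under buffered, non-enolising conditions that leave the tertiary alcohol, the β,γ-unsaturated ketone and C5 alone, erasing the C2 configuration so that it can be set anew.

Step 15
Reactants: 22 (1R,4R,5R)-4β-hydroxydauc-8-ene-2,6-dione
Product: 23 (1R,2S,4R,5S,6S)-dauc-8-ene-2α,4β,6α-triol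
Conditions: Me4NBH(OAc)3 (8 equiv), MeCN/AcOH 1:1, −30 → 0 °C
Reagents that add atoms: none
Why: In this hydroxyl-directed (Evans–Saksena) reduction the C4 hydroxyl exchanges onto boron and the resulting alkoxydiacetoxyborohydride delivers hydride internally to the β face of both flanking carbonyl groups, giving the 2α- and 6α-alcohols anti to the directing hydroxyl, while the acetoxyborohydride is too weak to reduce the ketones from outside.

Step 16
Reactants: 23 (1R,2S,4R,5S,6S)-dauc-8-ene-2α,4β,6α-triol; 24 angelic acid, (Z)-2-methylbut-2-enoic acid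
Product: 26 (1R,2S,4R,5S,6S)-2α,6α-bis[(Z)-2-methylbut-2-enoyloxy]dauc-8-en-4β-ol (CNP0303897.1), via mixed anhydride 25 (not isolated)
Conditions: 24 (6 equiv), 2,4,6-Cl3C6H2COCl (6 equiv), Et3N (7 equiv), toluene, 23 °C; then 23, 80 °C
Reagents that add atoms: none
Why: Yamaguchi esterification with the preformed mixed anhydride and no nucleophilic amine catalyst acylates both secondary alcohols without Z to E isomerisation of the angelate and leaves the hindered tertiary alcohol free.

**Compound list**

1 | (R)-4-(tert-butyldimethylsilyloxy)cyclopent-2-en-1-one | O=C1C=C[C@H](O[Si](C)(C)C(C)(C)C)C1 | starting material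
2 | [(3R,4R)-4-(tert-butyldimethylsilyloxy)-3-methylcyclopent-1-en-1-yl]oxy(trimethyl)silane, methyl trans to the silyloxy group | C[C@@H]1C=C(O[Si](C)(C)C)C[C@H]1O[Si](C)(C)C(C)(C)C | intermediate
3 | (R)-4-(tert-butyldimethylsilyloxy)-3-methylcyclopent-2-en-1-one | O=C1C=C(C)[C@H](O[Si](C)(C)C(C)(C)C)C1 | intermediate
4 | (4R)-2,3-dibromo-4-(tert-butyldimethylsilyloxy)-3-methylcyclopentan-1-one, mixture at C2 and C3 (dibromo ketone) | O=C1C(Br)C(C)(Br)[C@H](O[Si](C)(C)C(C)(C)C)C1 | intermediate
5 | (R)-2-bromo-4-(tert-butyldimethylsilyloxy)-3-methylcyclopent-2-en-1-one | O=C1C(Br)=C(C)[C@H](O[Si](C)(C)C(C)(C)C)C1 | intermediate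
6 | (1R,4R)-2-bromo-4-(tert-butyldimethylsilyloxy)-3-methyl-1-(propan-2-yl)cyclopent-2-en-1-ol, hydroxyl cis to the silyloxy group | BrC1=C(C)[C@H](O[Si](C)(C)C(C)(C)C)C[C@@]1(O)C(C)C | intermediate
7 | N-methoxy-N-methylacetamide | CC(=O)N(C)OC | starting material
8 | lithium (1R,4R)-4-(tert-butyldimethylsilyloxy)-2-lithio-3-methyl-1-(propan-2-yl)cyclopent-2-en-1-olate (dilithio alkoxide) | [Li]C1=C(C)[C@H](O[Si](C)(C)C(C)(C)C)C[C@@]1(O[Li])C(C)C | intermediate
9 | 1-[(3R,5R)-3-(tert-butyldimethylsilyloxy)-5-hydroxy-2-methyl-5-(propan-2-yl)cyclopent-1-en-1-yl]ethan-1-one | CC(=O)C1=C(C)[C@H](O[Si](C)(C)C(C)(C)C)C[C@@]1(O)C(C)C | intermediate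
10 | (3R,5R)-3-(tert-butyldimethylsilyloxy)-2-methyl-5-(propan-2-yl)-5-(triethylsilyloxy)-1-[1-(triethylsilyloxy)ethenyl]cyclopent-1-ene | C=C(O[Si](CC)(CC)CC)C1=C(C)[C@H](O[Si](C)(C)C(C)(C)C)C[C@@]1(O[Si](CC)(CC)CC)C(C)C | intermediate
11 | methyl acetoacetate | COC(=O)CC(C)=O | starting material
12 | methyl 2-diazo-3-oxobutanoate | COC(=O)C(=[N+]=[N-])C(C)=O | intermediate
13 | methyl 2-diazo-3-hydroxybutanoate (racemic) | COC(=O)C(=[N+]=[N-])C(C)O | intermediate
14 | methyl 2-diazo-3-(dichlorophosphoryloxy)butanoate (dichlorophosphate ester) | COC(=O)C(=[N+]=[N-])C(C)OP(=O)(Cl)Cl | intermediate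
15 | methyl 2-diazobut-3-enoate | COC(=O)C(=[N+]=[N-])C=C | intermediate
16 | methyl 1-ethenyl-2-[(3R,5R)-3-(tert-butyldimethylsilyloxy)-2-methyl-5-(propan-2-yl)-5-(triethylsilyloxy)cyclopent-1-en-1-yl]-2-(triethylsilyloxy)cyclopropane-1-carboxylate, ethenyl cis to the cyclopentenyl group (cis-divinylcyclopropane) | COC(=O)[C@]1(C=C)C[C@@]1(O[Si](CC)(CC)CC)C2=C(C)[C@H](O[Si](C)(C)C(C)(C)C)C[C@@]2(O[Si](CC)(CC)CC)C(C)C | intermediate
17 | methyl (1R,2R,4R)-2β-(tert-butyldimethylsilyloxy)-4β,6-bis(triethylsilyloxy)dauca-5,8-dien-14-oate | COC(=O)C1=CC[C@@]2(C)[C@H](O[Si](C)(C)C(C)(C)C)C[C@@](O[Si](CC)(CC)CC)(C(C)C)C2=C(O[Si](CC)(CC)CC)C1 | intermediate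
18 | (1R,2R,4R)-2β-(tert-butyldimethylsilyloxy)-4β,6-bis(triethylsilyloxy)dauca-5,8-dien-14-ol | OCC1=CC[C@@]2(C)[C@H](O[Si](C)(C)C(C)(C)C)C[C@@](O[Si](CC)(CC)CC)(C(C)C)C2=C(O[Si](CC)(CC)CC)C1 | intermediate
19 | (1R,2R,4R)-2β-(tert-butyldimethylsilyloxy)-4β,6-bis(triethylsilyloxy)dauca-5,8-dien-14-yl methanesulfonate (allylic mesylate) | CS(=O)(=O)OCC1=CC[C@@]2(C)[C@H](O[Si](C)(C)C(C)(C)C)C[C@@](O[Si](CC)(CC)CC)(C(C)C)C2=C(O[Si](CC)(CC)CC)C1 | intermediate
20 | (1R,2R,4R)-2β-(tert-butyldimethylsilyloxy)-4β,6-bis(triethylsilyloxy)dauca-5,8-diene | CC1=CC[C@@]2(C)[C@H](O[Si](C)(C)C(C)(C)C)C[C@@](O[Si](CC)(CC)CC)(C(C)C)C2=C(O[Si](CC)(CC)CC)C1 | intermediate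
21 | (1R,2R,4R,5R)-2β,4β-dihydroxydauc-8-en-6-one, trans-fused | CC1=CC[C@@]2(C)[C@H](O)C[C@@](O)(C(C)C)[C@@H]2C(=O)C1 | intermediate
22 | (1R,4R,5R)-4β-hydroxydauc-8-ene-2,6-dione | CC1=CC[C@@]2(C)C(=O)C[C@@](O)(C(C)C)[C@@H]2C(=O)C1 | intermediate
23 | (1R,2S,4R,5S,6S)-dauc-8-ene-2α,4β,6α-triol | CC1=CC[C@@]2(C)[C@@H](O)C[C@@](O)(C(C)C)[C@@H]2[C@@H](O)C1 | intermediate
24 | angelic acid, (Z)-2-methylbut-2-enoic acid | C/C=C(/C)C(=O)O | starting material
25 | (Z)-2-methylbut-2-enoic 2,4,6-trichlorobenzoic anhydride (mixed anhydride) | C/C=C(/C)C(=O)OC(=O)c1c(Cl)cc(Cl)cc1Cl | intermediate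
26 | CNP0303897.1, (1S,3R,3aS,4S,8aR)-3-hydroxy-6,8a-dimethyl-3-(propan-2-yl)-1,2,3,3a,4,5,8,8a-octahydroazulene-1,4-diyl bis[(2Z)-2-methylbut-2-enoate] | C/C=C(/C)C(=O)O[C@H]1CC(C)=CC[C@@]2(C)[C@@H](OC(=O)/C(C)=C\C)C[C@@](O)(C(C)C)[C@H]12 | target

**Step count**

Total: 16 steps. Longest linear sequence: 13 steps (steps 1–6 and 10–16, from 1). The diazo ester branch (steps 7–9) joins at step 10.

**Steps most likely to fail**

1. Step 10. The Cope rearrangement may stall at the fully substituted C1 terminus beside the crowded C4 centre; the diazo ester may be lost to cyclisation or carbene dimerisation before it cyclopropanates; or the catalyst may fail to reinforce the substrate so that C10 bonds to the wrong face of C1. The fallback sets out from bromo alcohol 6 and comes back to the route at diketone 22; it sets the quaternary centre by an anionic oxy-Cope rearrangement and closes the seven-membered ring by metathesis. Lithiation of 6 as in step 5 (dilithio alkoxide 8) and formylation with DMF should give (3R,5R)-3-(tert-butyldimethylsilyloxy)-5-hydroxy-2-methyl-5-(propan-2-yl)cyclopent-1-ene-1-carbaldehyde F1. Allylmagnesium bromide then adds to the aldehyde to give the bis-allylic diol F2 (either carbinol epimer serves). KH with 18-crown-6 in THF triggers the oxy-Cope shift, which should carry the allyl group to C1 on the face anti to the C2 silyloxy group and, after protonation, leave the cyclopentanecarbaldehyde F3. 2-Methylallylmagnesium chloride converts this into the diene diol F4, and (H2IMes)(PCy3)Cl2Ru=CHPh (second-generation Grubbs catalyst) closes the C8=C9 alkene to give the hydroazulene diol F5. Bu4NF removes the silyl group to give the triol F6, and Dess–Martin oxidation of both secondary alcohols gives 22.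

2. Step 13. Protonation at C5 may show poor facial selectivity and give the cis ring fusion; the C8=C9 alkene may drift into conjugation with the C6 ketone; or the β-hydroxy ketone may undergo retro-aldol cleavage or dehydration while the hindered silyl ethers are being removed. The fallback sets out from 20 and comes back at 21; it separates the protonation from the deprotection and makes it a kinetic, reagent-controlled event. MeLi in THF at 0 °C cleaves only the enol silyl ether to give the regiodefined lithium enolate F7. This is quenched at −78 °C with a hindered proton donor (2,6-di-tert-butyl-4-methylphenol), which must approach the less screened α face, to give the bis-silyl ketone F8. HF·pyridine in THF then removes both silyl ethers under non-basic conditions and gives 21.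

3. Step 15. Internal hydride delivery to the cyclopentanone carbonyl group at C2 may fail, or external attack from the α face may take over and return the 2β-alcohol; the β-hydroxy diketone may also lose the C4 hydroxyl by elimination. The fallback sets out from 21 and comes back at 23; it inverts C2 by substitution instead of oxidation and reduction. Mitsunobu reaction of 21 (4-nitrobenzoic acid, PPh3, DIAD, toluene) should give the inverted 2α-nitrobenzoate ketone F9. Me4NBH(OAc)3 then reduces the single C6 ketone under direction of the C4 hydroxyl to give the nitrobenzoate diol F10, and K2CO3 in MeOH removes the ester to give 23.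

**Further compounds**

F1 | step 10 | (3R,5R)-3-(tert-butyldimethylsilyloxy)-5-hydroxy-2-methyl-5-(propan-2-yl)cyclopent-1-ene-1-carbaldehyde | O=CC1=C(C)[C@H](O[Si](C)(C)C(C)(C)C)C[C@@]1(O)C(C)C
F2 | step 10 | 1-[(3R,5R)-3-(tert-butyldimethylsilyloxy)-5-hydroxy-2-methyl-5-(propan-2-yl)cyclopent-1-en-1-yl]but-3-en-1-ol, carbinol epimers (bis-allylic diol) | C=CCC(O)C1=C(C)[C@H](O[Si](C)(C)C(C)(C)C)C[C@@]1(O)C(C)C
F3 | step 10 | 3-(tert-butyldimethylsilyloxy)-5-hydroxy-2-methyl-2-(prop-2-en-1-yl)-5-(propan-2-yl)cyclopentane-1-carbaldehyde, allyl anti to the silyloxy group (cyclopentanecarbaldehyde) | C=CC[C@@]1(C)[C@H](O[Si](C)(C)C(C)(C)C)C[C@@](O)(C(C)C)[C@@H]1C=O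
F4 | step 10 | 1-[3-(tert-butyldimethylsilyloxy)-5-hydroxy-2-methyl-2-(prop-2-en-1-yl)-5-(propan-2-yl)cyclopentyl]-3-methylbut-3-en-1-ol, carbinol epimers (diene diol) | C=CC[C@@]1(C)[C@H](O[Si](C)(C)C(C)(C)C)C[C@@](O)(C(C)C)[C@@H]1C(O)CC(C)=C
F5 | step 10 | 2β-(tert-butyldimethylsilyloxy)dauc-8-ene-4β,6-diol, C6 epimers (hydroazulene diol) | CC1=CC[C@@]2(C)[C@H](O[Si](C)(C)C(C)(C)C)C[C@@](O)(C(C)C)[C@@H]2C(O)C1
F6 | step 10 | dauc-8-ene-2β,4β,6-triol, C6 epimers (triol) | CC1=CC[C@@]2(C)[C@H](O)C[C@@](O)(C(C)C)[C@@H]2C(O)C1
F7 | step 13 | lithium (1R,2R,4R)-2β-(tert-butyldimethylsilyloxy)-4β-(triethylsilyloxy)dauca-5,8-dien-6-olate (lithium enolate) | CC1=CC[C@@]2(C)[C@H](O[Si](C)(C)C(C)(C)C)C[C@@](O[Si](CC)(CC)CC)(C(C)C)C2=C(O[Li])C1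
F8 | step 13 | 2β-(tert-butyldimethylsilyloxy)-4β-(triethylsilyloxy)dauc-8-en-6-one, trans-fused (bis-silyl ketone) | CC1=CC[C@@]2(C)[C@H](O[Si](C)(C)C(C)(C)C)C[C@@](O[Si](CC)(CC)CC)(C(C)C)[C@@H]2C(=O)C1
F9 | step 15 | 4β-hydroxy-6-oxodauc-8-en-2α-yl 4-nitrobenzoate (nitrobenzoate ketone) | CC1=CC[C@@]2(C)[C@@H](OC(=O)c3ccc(cc3)[N+](=O)[O-])C[C@@](O)(C(C)C)[C@@H]2C(=O)C1
F10 | step 15 | 4β,6α-dihydroxydauc-8-en-2α-yl 4-nitrobenzoate (nitrobenzoate diol) | CC1=CC[C@@]2(C)[C@@H](OC(=O)c3ccc(cc3)[N+](=O)[O-])C[C@@](O)(C(C)C)[C@@H]2[C@@H](O)C1
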